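In this flask the forward link step, counted alone with J as charged, has a half-life of Q of 0.25 h, far shorter than the 440 d of the loss to Z, and you have 10 d.

Q 2.0 M; J 2.04 M; L 0.0200 M; time 10 d

    Q + J ⇌ Q.J (K1 = 1.6 M⁻¹, k1 = 0.023 M⁻¹ min⁻¹)
    Q + L → Q.L (k2 = 0.48 M⁻¹ min⁻¹)
    Q → Z (k3 = 1.1 × 10⁻⁶ min⁻¹)

- average number of monomer units in a chain (unreacted monomers counted as chains of one) at 10 d
- part of the Q that has reacted at 10 d

- each monomer carries two end groups and L one, which caps an end: a chain counts once for every two ends that are left, dead ends included; the units are half of the end groups of the two monomers charged
- what has gone from Q into another species counts as reacted, even if it can come back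
- run time (flask): 10 d

So count turnovers. The run holds 975 forward half-lives of linking but 0.0227 of loss, which makes this flask a matter of balance, thermodynamic rather than kinetic control. L has a half-life of 0.722 min against Q as charged, so I take the charge of L off the Q that can link. With x as Q.J, I then solve:

x = 1.6 M⁻¹ × (1.98 M − x) × (2.04 M − x)

This gives 1.16 M, the quantity to carry: the link count at balance, the c(Q.J) at which the way forward and the way back cancel.

Way one counts the ends of the monomers. Each link removes two, while capping and the loss to Z remove none, since capped and dead ends still count:

dp = 4.04 M / 1.72 M = 2.34

For c, I add the capped Q and the loss to Z, 0.0130 M, which gives 59.6%.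

Way two is the Carothers rule, one over the unreacted part of Q: 2.47, higher than way one. They part, and the rule cheats: it treats every reacted Q as a link, though Q.L and Z are none, and it ignores the J charged beyond Q. I keep the count of ends.

The forecast gives 2.33 and 59.3%, on the ground that “the link equilibrium settles within hours”, and its c stands 0.30 percentage points below mine.

This flask gives 2.33 and 59.3%, with 57.7% of the Q charged in Q.J at 10.0 d, and my x is 57.9% of that charge. The way back from Q.J has the largest single effect on chain length in this flask: the same run without it reaches a dp of 50.3 against 2.33. For a neighbour charged with 0.80 M of Q, the same balance gives 0.550 M of links and a dp of 1.63, and that flask reads 1.63.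

(The numbers were drawn at random within sensible limits; the run is a simulation.)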